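## Structural features

The target consists of two 2,3-dihydro-1-benzofurans: the unprimed one (O1, C2, C3, fused to benzene ring A, C3a–C7a) carries the formyl group on C5 and a 4-hydroxyphenyl group on C2, and the primed one (O1', C2', C3', fused to resorcinol ring B, C3a'–C7a') carries a hydroxyl on C6', a 4-hydroxyphenyl group on C2' and a 3,5-dihydroxyphenyl group on C3'. The two units are joined by a single bond from the sp3 carbon C3 to the arene carbon C4', which lies next to the ring-fusion carbon C3a' and meta to both oxygens of ring B. Four stereocentres form two vicinal pairs, C2/C3 and C2'/C3'; all are R and each pair is trans, but ring B insulates the pairs from each other, so neither can be relied on to direct the other. The fragile elements are the two benzylic aryl ether bonds C2–O1 and C2'–O1' (para-oxygenated benzylic carbons that ionise under acid), the aldehyde, and five oxidation-prone phenols; these are carried as a nitrile and as methyl ethers until the end. The real difficulty is twofold: absolute control in two independent rings, and the congested C3–C4' bond to an arene position that electrophilic substitution cannot reach. The key step uses the fact that the formyl carbon on C5 is para to C7a: a nitrile in its place makes a C7a–F bond open to displacement by a C2 alkoxide. An ester on C3 makes the ketone precursor configurationally labile for dynamic kinetic resolution and later serves as the radical precursor for the C3–C4' bond.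

## Logic of the disconnections

**23 to 22.** The five O–CH3 bonds are cut last. Methyl ethers are the only phenol protection that survives every earlier step (Lewis acids, hydride, base, carbenoid, photoredox), and one global cleavage removes them all. The forward step must cleave five ethers without destroying the two acid-labile benzylic C–O bonds; since both rings are already trans, reversible ionisation can only return the same isomers.

**22 to 20 (through 21).** The formyl group is traced back to a nitrile on C5. This is the group that makes the key step possible and it is inert to all intermediate chemistry. The forward step needs a hydride reduction that stops at the aldimine; nothing else in 20 is reducible.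

**20 to 9 and 19.** The C3–C4' bond is cut. This divides the molecule into two halves of similar size, each holding one pair of stereocentres, so each enantioselective step is run on a small fragment. C3 becomes a radical generated by decarboxylation and C4' an aryl bromide. The forward step must form a crowded sp3–sp2 bond and must place the new aryl group trans to the C2 aryl group; C3 is planar in the radical, so its configuration is set anew here.

**9 to 8 to 6 (through 7), the strategic cut.** After ester hydrolysis, the O1–C7a bond and the C2–H bond are cut, giving an acyclic β-keto ester. One catalyst then sets C2, the ester equilibrates C3, and the ring closes in the same flask. The forward step demands that the alkoxide displaces fluoride faster than it fragments. The precursor keeps fluoride and nitrile for that reason, and keeps the methyl ester so that it can later be removed with hydroxide and not with acid, which the C2–O1 bond of 8 would not tolerate.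

**6 to 4 and 5.** The C2–C3 bond is cut as a Claisen-type acylation. This separates the anisoyl unit from the arylacetate and leaves no stereochemistry to control.

**4 to 1 and 2 (through 3).** The C3–C3a bond is cut as a cross-coupling of a zinc ester enolate with the aryl bromide. Compared with a malonate arylation followed by hot dealkoxycarbonylation, this saves a step and spares the SNAr-active C–F bond from hot nucleophilic conditions. The forward step must select C–Br over C–F and must not add the enolate to the nitrile.

**19 to 18 to 16 (through 17).** First the configuration at C2' is traced to its cis epimer, then the C2'–C3' bond is cut as a carbenoid insertion into a benzylic ether C–H bond. The catalyst sets C3'; C2' is corrected afterwards under thermodynamic control. The forward step needs a diaryl carbenoid that inserts 1,5 into the ether methylene with high facial selectivity despite an ortho bromine.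

**16 to 15 to 13 and 14.** The C=N bond and the O–CH2 ether bond are cut. The benzyl ether delivers both C2' with its aryl group and the oxygen that becomes O1'. The forward condensation must succeed at a carbonyl flanked by two ortho substituents.

**13 to 10 and 11 (through 12).** The C3'–C3a' bond is cut as a Friedel–Crafts acylation, together with one O–CH3 bond. The symmetry of 10 removes any question of which ortho position is acylated, and chelation to the new carbonyl singles out the one methoxy group that must become the free phenol. Bromine on C4' must be present from the start, because that position is meta to both oxygens and cannot be halogenated later.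

## Other disconnections considered

**Alternative 1:** The cut removes two neighbouring bonds of ring B at once, C3–C4' and C3'–C3a', so that ring B enters as an aryne and is inserted into a keto ester that already holds C3 and C3'.

- *Forward key step.* A fluoride source would release the aryne from A1 in the presence of A2. The enolate carbon of A2 should add to the aryne carbon meta to the flanking methoxy group; the aryl anion formed next to that methoxy group should attack the ketone, and fragmentation of the strained alkoxide would give A3.
- *In favour.* A3 holds the complete substitution pattern of ring B with both carbon handles in the right places, and the regiochemistry rests on a well-understood inductive effect. The C3–C4' bond is made early, on small achiral fragments, by a polar reaction. On this point the alternative is the better plan, because the chosen route makes that bond late by a crowded radical–nickel coupling (step 10).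
- *Against it here.* A1 is not a stock compound and needs several steps. A3 has no stereocentre, so all four must be installed afterwards on one crowded core. The ester carbon of A3 would have to become C2 (conversion into the anisyl ketone), and ring A would be attached to C3 by ketone α-arylation with 1. The reduction/SNAr closure would then run on an α,α-diaryl ketone, where C3 is fixed in the reduction itself and no ester remains to equilibrate it to trans. The ketone of A3, once flanked by an ether and the whole unprimed unit, is the worst case for the carbonyl condensation of step 7, and its carbenoid could also insert into the C2–H bond of the neighbouring ring.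
- *Comparison.* On structure, the alternative addresses the substitution pattern of ring B more directly. On mechanism, aryne insertion and decarboxylative arylation are equally well founded as bond-forming events, so the two plans are equal there. On step economy, the count is similar, but the sequence is linear and places both catalyst-controlled steps late on the same intermediate, whereas the chosen plan sets each pair of stereocentres on a separate fragment.

**Alternative 2:** The cut goes through C4'–C5' and C3a'–C7a'; ring B is not brought in but built by cycloaddition onto an alkyne that already hangs on C3.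

- *Forward key step.* Ynone A4 and the Brassard diene A5 would combine in a Diels–Alder reaction, and loss of methanol and of silicon would aromatise the adduct to A6.
- *Structural correction.* The methylene terminus of A5 must bond to the alkyne carbon remote from the carbonyl (C4'), and the ketene acetal carbon must bond to C3a'. The methoxy group on C3 of the diene therefore ends on C6', and the oxygen left on the ketene acetal carbon ends as the free phenol on C7a', ortho to the ketone. A6 is accordingly written as the 6-hydroxy-4-methoxyphenyl ketone; the reverse arrangement (hydroxyl on C6', methoxy on C7a') cannot arise from this diene.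
- *In favour.* The regiochemistry of a strongly polarised diene/ynone pair is dependable. A6 has the free phenol exactly where O1' is needed, so no selective demethylation is required; on this point the alternative is better than step 5 of the chosen plan. No hindered sp3–sp2 coupling is needed, and the step is metal-free and thermally robust, which makes it at least the equal of step 10 in scalability.
- *Against it here.* A4 must be made from a C3 carboxylate through an aldehyde, an alkyne and an acylation, with an epimerisable C3 on the way. The bromine on C5 of A4 does not activate an SNAr closure, so ring A would need another origin, or a late formylation by halogen–metal exchange. After the annulation the ketone of A6 sits between the phenol oxygen and the whole unprimed unit, which is again the most hindered setting for building the primed ring.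
- *Comparison.* On structure, it constructs the crowded arene instead of coupling to it, which is attractive. On mechanism, it is a pericyclic step with predictable orientation. On step economy, it is longer and fully linear, since three or four steps go into A4 and five more follow A6.

**Alternative 3:** The cut goes through C2'–C3' and O1'–C2' of the primed dihydrofuran, a [4+1] disconnection into an ortho-quinone methide and a one-carbon ylide.

- *Forward key step.* A carbonate base would expel sulfinate from the phenol sulfone A7 (written as the p-tolyl sulfone by way of example) to give the ortho-quinone methide, and would deprotonate the chiral sulfonium salt A8 (a C2-symmetric thiolanium salt, written by way of example; the antipode needed would have to be established). The ylide carbon should add to C3', and the phenoxide should then displace the sulfide at C2', giving A9, which is identical with 19.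
- *In favour.* Both stereocentres of the primed ring and the trans relationship would be set in one operation from an achiral precursor. There is no hydrazone at a hindered ketone, no diazo compound and no separate epimerisation. In step count for this ring the alternative is the better plan (one step against steps 7 to 9), and it is operationally simpler.
- *Against it here.* Enantiocontrol with semi-stabilised benzyl ylides depends on the reversibility of betaine formation, which is the same feature that gives the trans product, so the enantiomeric purity is less secure than with a catalyst-controlled insertion. The chiral reagent is stoichiometric. A7 needs two extra steps from 13 (reduction and sulfinate substitution). The disconnection does not address ring A or the C3–C4' bond at all.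
- *Comparison.* On structure, it leads to the same fragment 19, so the two plans are equal in everything that follows. On mechanism, it exchanges a catalytic carbenoid insertion for a stoichiometric ylide annulation with a more open transition state. On step economy, it would shorten the branch by about one step. It is therefore held as the fallback for step 8 and not as the main line.

Key step: step 3

Assumption: in step 8, Rh2(R-PTAD)4 is written for the antipode of the catalyst that gives the 3R centre of 18; if the sense of induction with this substrate is the reverse, Rh2(S-PTAD)4 is taken and nothing else changes.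

## Route

Step 1
Reactants: 1 3-bromo-4-fluorobenzonitrile; 2 methyl bromoacetate
Product: 4 methyl 2-(5-cyano-2-fluorophenyl)acetate, via bromozinc ester enolate 3 (not isolated)
Conditions: 2, Zn dust (Me3SiCl-activated), THF, 35 °C; then 1, Pd(dba)2 (2 mol%), XPhos (4 mol%), THF, 25 °C
Reagents that add atoms: none
Why: Negishi-type coupling of a Reformatsky reagent (palladium-catalysed α-arylation of a zinc ester enolate): zerovalent palladium inserts into C–Br far more readily than into C–F, and at room temperature the mild zinc enolate should neither displace the activated fluoride nor add to the nitrile (Blaise addition needs heat).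

Step 2
Reactants: 4 methyl 2-(5-cyano-2-fluorophenyl)acetate; 5 4-methoxybenzoyl chloride
Product: 6 methyl 2-(5-cyano-2-fluorophenyl)-3-(4-methoxyphenyl)-3-oxopropanoate (racemic)
Conditions: LiN(SiMe3)2 (2.1 equiv), THF, −78 °C; then 5 (1.0 equiv), −78 → −40 °C; aq. NH4Cl
Reagents that add atoms: none
Why: Crossed Claisen C-acylation of a lithium ester enolate with an aroyl chloride; the second equivalent of base converts the more acidic β-keto ester into its enolate as it forms, which should prevent a second acylation, and the new centre is deliberately left racemic and labile.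

Step 3
Reactants: 6 methyl 2-(5-cyano-2-fluorophenyl)-3-(4-methoxyphenyl)-3-oxopropanoate
Product: 8 methyl (2R,3R)-5-cyano-2-(4-methoxyphenyl)-2,3-dihydro-1-benzofuran-3-carboxylate, via hydroxy ester 7 (not isolated)
Conditions: RuCl[(R,R)-TsDPEN](p-cymene) (1 mol%), HCO2H/Et3N (5:2, 3 equiv HCO2H), DMF, 30 °C; then THF, −40 °C, KOtBu (5 equiv), −40 → −20 °C; AcOH quench
Reagents that add atoms: none
Why: The ruthenium hydride formed from formate passes hydride and proton to the ketone through the six-membered outer-sphere transition state of metal–ligand bifunctional transfer hydrogenation, with the anisyl ring held under the cymene ligand, so the (R,R) ligand should give the (R)-carbinol as it does with simple aryl alkyl ketones. Because the α-hydrogen of 6 is flanked by ketone, ester and an electron-poor aryl group, the enantiomers of 6 should interconvert through the enol much faster than either is reduced, so all material is channelled into 7 with the carbinol centre fixed (dynamic kinetic resolution). KOtBu then generates the alkoxide, which adds ipso to fluorine at C7a; the Meisenheimer anion carries its charge on C3a, C5 and C7 and is stabilised by the C5 nitrile, and loss of fluoride forms O1–C7a and closes the dihydrofuran by a 5-exo-trig addition–elimination. The closest known reactions are the ruthenium/TsDPEN transfer hydrogenation of α-aryl β-keto esters with dynamic kinetic resolution and the intramolecular SNAr etherification of para-cyano aryl fluorides, here run one after the other in one flask. C2 is set by the catalyst and is not touched again because its C–O bond is never broken, while C3 is set thermodynamically: the excess base equilibrates the ester-bearing centre to trans through its enolate whatever the syn/anti ratio of 7. The step needs reduction of the ketone beside nitrile and ester, which the hydride-transfer catalyst secures, and it needs ring closure to outrun retro-aldol cleavage and E1cB dehydration of 7, which the para nitrile, the fluoride leaving group and the low temperature are meant to secure; tert-butoxide itself is too hindered to displace fluoride. Opening of 8 by loss of phenoxide from the C3 enolate would be the reverse of a 5-endo-trig closure and is stereoelectronically disfavoured, which should protect C2 during the equilibration.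

Step 4
Reactants: 8 methyl (2R,3R)-5-cyano-2-(4-methoxyphenyl)-2,3-dihydro-1-benzofuran-3-carboxylate
Product: 9 (2R,3R)-5-cyano-2-(4-methoxyphenyl)-2,3-dihydro-1-benzofuran-3-carboxylic acid
Conditions: LiOH·H2O (2 equiv), THF/H2O (3:1), 0 °C → rt; then 1 M aq. HCl to pH 3, 0 °C
Reagents that add atoms: lithium hydroxide, [Li+].[OH-]
Why: Ester saponification by acyl–oxygen cleavage; the nitrile is inert to cold hydroxide, C2 is not affected, and any epimerisation at C3 is harmless because trans is favoured and this centre becomes planar in step 10.

Step 5
Reactants: 10 1-bromo-3,5-dimethoxybenzene; 11 3,5-dimethoxybenzoyl chloride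
Product: 13 (2-bromo-6-hydroxy-4-methoxyphenyl)(3,5-dimethoxyphenyl)methanone, via methoxy ketone 12 (not isolated)
Conditions: AlCl3 (2.5 equiv), CH2Cl2, 0 °C → rt; ice/H2O
Reagents that add atoms: none
Why: Friedel–Crafts acylation at the position ortho to bromine and para to a methoxy group (the two such positions are equivalent, and this is the site such an arene takes electrophiles), followed by chelation-controlled demethylation: AlCl3 bridged between the new carbonyl and the one flanking methoxy group cleaves only that ether, which marks the oxygen that becomes O1'.

Step 6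
Reactants: 13 (2-bromo-6-hydroxy-4-methoxyphenyl)(3,5-dimethoxyphenyl)methanone; 14 4-methoxybenzyl chloride
Product: 15 {2-bromo-4-methoxy-6-[(4-methoxybenzyl)oxy]phenyl}(3,5-dimethoxyphenyl)methanone
Conditions: K2CO3 (2 equiv), Bu4NI (10 mol%), DMF, 60 °C
Reagents that add atoms: none
Why: Williamson ether synthesis on the only free phenol; the benzyl group introduced here supplies C2' and its aryl ring.

Step 7
Reactants: 15 {2-bromo-4-methoxy-6-[(4-methoxybenzyl)oxy]phenyl}(3,5-dimethoxyphenyl)methanone
Product: 16 [{2-bromo-4-methoxy-6-[(4-methoxybenzyl)oxy]phenyl}(3,5-dimethoxyphenyl)methylidene]hydrazine (E/Z mixture)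
Conditions: N2H4·H2O (15 equiv), AcOH (cat.), n-BuOH, 100 °C
Reagents that add atoms: hydrazine (as the hydrate), NN
Why: Acid-catalysed hydrazone condensation; the large excess of the small α-effect nucleophile and the high temperature are chosen for the doubly ortho-substituted carbonyl, and the unactivated aryl bromide and the ethers should not react.

Step 8
Reactants: 16 [{2-bromo-4-methoxy-6-[(4-methoxybenzyl)oxy]phenyl}(3,5-dimethoxyphenyl)methylidene]hydrazine
Product: 18 (2S,3R)-4-bromo-3-(3,5-dimethoxyphenyl)-6-methoxy-2-(4-methoxyphenyl)-2,3-dihydro-1-benzofuran, via diazo compound 17 (not isolated)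
Conditions: MnO2 (8 equiv), CH2Cl2, 0 °C → rt; filter; Rh2(R-PTAD)4 (1 mol%), CH2Cl2, 0 °C
Reagents that add atoms: none
Why: Oxidation of the hydrazone to the diaryldiazomethane and enantioselective intramolecular 1,5 C–H insertion of the derived dirhodium donor/donor carbenoid into the electron-rich benzylic ether methylene; the chiral carboxylate ligands select the face of the carbenoid carbon (C3') and the concerted, hydride-shift-like transition state should give the cis ring, so C3' is set by the catalyst and C2' is set relative to it.

Step 9
Reactants: 18 (2S,3R)-4-bromo-3-(3,5-dimethoxyphenyl)-6-methoxy-2-(4-methoxyphenyl)-2,3-dihydro-1-benzofuran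
Product: 19 (2R,3R)-4-bromo-3-(3,5-dimethoxyphenyl)-6-methoxy-2-(4-methoxyphenyl)-2,3-dihydro-1-benzofuran
Conditions: BF3·OEt2 (0.5 equiv), CH2Cl2, −40 → 0 °C; aq. NaHCO3
Reagents that add atoms: none
Why: Acid-mediated epimerisation by reversible SN1 ionisation of the C2'–O1' bond (para-methoxybenzylic cation tethered to the phenoxide) and re-closure under thermodynamic control to the trans ring; C3' is not involved, so its catalyst-derived configuration now fixes C2' as R.

Step 10
Reactants: 9 (2R,3R)-5-cyano-2-(4-methoxyphenyl)-2,3-dihydro-1-benzofuran-3-carboxylic acid; 19 (2R,3R)-4-bromo-3-(3,5-dimethoxyphenyl)-6-methoxy-2-(4-methoxyphenyl)-2,3-dihydro-1-benzofuran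
Product: 20 (2R,3R)-3-[(2R,3R)-3-(3,5-dimethoxyphenyl)-6-methoxy-2-(4-methoxyphenyl)-2,3-dihydro-1-benzofuran-4-yl]-2-(4-methoxyphenyl)-2,3-dihydro-1-benzofuran-5-carbonitrile
Conditions: 9 (1.5 equiv), 19 (1.0 equiv), Ir[dF(CF3)ppy]2(dtbbpy)PF6 (2 mol%), NiCl2·glyme (10 mol%), dtbbpy (15 mol%), Cs2CO3 (1.5 equiv), DMF, blue LEDs (450 nm), 25 °C
Reagents that add atoms: none
Why: Nickel/photoredox decarboxylative arylation of an α-aryl carboxylic acid: the excited iridium photocatalyst oxidises the carboxylate, loss of CO2 gives the planar benzylic C3 radical, zerovalent nickel inserts into the C4'–Br bond, and radical capture followed by reductive elimination from trivalent nickel forms C3–C4'; the bulky nickel–aryl unit should bond to the face of C3 away from the C2 aryl group, which sets C3 trans, and β-scission of the C2–O1 bond from the radical is disfavoured because that bond lies in the nodal plane of the radical orbital.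

Step 11
Reactants: 20 (2R,3R)-3-[(2R,3R)-3-(3,5-dimethoxyphenyl)-6-methoxy-2-(4-methoxyphenyl)-2,3-dihydro-1-benzofuran-4-yl]-2-(4-methoxyphenyl)-2,3-dihydro-1-benzofuran-5-carbonitrile
Product: 22 (2R,3R)-3-[(2R,3R)-3-(3,5-dimethoxyphenyl)-6-methoxy-2-(4-methoxyphenyl)-2,3-dihydro-1-benzofuran-4-yl]-2-(4-methoxyphenyl)-2,3-dihydro-1-benzofuran-5-carbaldehyde, via aldimine 21 (not isolated)
Conditions: iBu2AlH (1.5 equiv), CH2Cl2, −78 °C; then 1 M aq. HCl/THF, 0 °C
Reagents that add atoms: water, O
Why: Partial reduction of a nitrile with a dialkylaluminium hydride: one hydride adds and the N-aluminated aldimine is stable at −78 °C, so no second hydride is delivered; brief cold aqueous acid hydrolyses it to the aldehyde, and the ethers and stereocentres are untouched.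

Step 12
Reactants: 22 (2R,3R)-3-[(2R,3R)-3-(3,5-dimethoxyphenyl)-6-methoxy-2-(4-methoxyphenyl)-2,3-dihydro-1-benzofuran-4-yl]-2-(4-methoxyphenyl)-2,3-dihydro-1-benzofuran-5-carbaldehyde
Product: 23 (2R,3R)-3-[(2R,3R)-3-(3,5-dihydroxyphenyl)-6-hydroxy-2-(4-hydroxyphenyl)-2,3-dihydro-1-benzofuran-4-yl]-2-(4-hydroxyphenyl)-2,3-dihydro-1-benzofuran-5-carbaldehyde
Conditions: BBr3 (15 equiv), CH2Cl2, −78 → 0 °C; then ice/H2O
Reagents that add atoms: none
Why: Lewis-acid cleavage of aryl methyl ethers (bromide attacks the methyl group of each boron-complexed ether in an SN2 step); the aldehyde is only complexed and returns on hydrolysis, and any reversible ionisation of the benzylic ring C–O bonds can only re-close to the trans rings already present.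

## Compound list

1 | 3-bromo-4-fluorobenzonitrile | N#Cc1ccc(F)c(Br)c1 | starting material
2 | methyl bromoacetate | COC(=O)CBr | starting material
3 | bromo(2-methoxy-2-oxoethyl)zinc (Reformatsky reagent) | COC(=O)C[Zn]Br | intermediate (not isolated)
4 | methyl 2-(5-cyano-2-fluorophenyl)acetate | COC(=O)Cc1cc(C#N)ccc1F | intermediate
5 | 4-methoxybenzoyl chloride | COc1ccc(cc1)C(Cl)=O | starting material
6 | methyl 2-(5-cyano-2-fluorophenyl)-3-(4-methoxyphenyl)-3-oxopropanoate (racemic) | COC(=O)C(c1cc(C#N)ccc1F)C(=O)c1ccc(OC)cc1 | intermediate
7 | methyl (3R)-2-(5-cyano-2-fluorophenyl)-3-hydroxy-3-(4-methoxyphenyl)propanoate (both C2 epimers) | COC(=O)C(c1cc(C#N)ccc1F)[C@@H](O)c1ccc(OC)cc1 | intermediate (not isolated)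
8 | methyl (2R,3R)-5-cyano-2-(4-methoxyphenyl)-2,3-dihydro-1-benzofuran-3-carboxylate | N#Cc1ccc2c(c1)[C@@H](C(=O)OC)[C@H](c1ccc(OC)cc1)O2 | intermediate
9 | (2R,3R)-5-cyano-2-(4-methoxyphenyl)-2,3-dihydro-1-benzofuran-3-carboxylic acid | N#Cc1ccc2c(c1)[C@@H](C(=O)O)[C@H](c1ccc(OC)cc1)O2 | intermediate
10 | 1-bromo-3,5-dimethoxybenzene | COc1cc(Br)cc(OC)c1 | starting material
11 | 3,5-dimethoxybenzoyl chloride | COc1cc(cc(OC)c1)C(Cl)=O | starting material
12 | (2-bromo-4,6-dimethoxyphenyl)(3,5-dimethoxyphenyl)methanone | COc1cc(Br)c(C(=O)c2cc(OC)cc(OC)c2)c(OC)c1 | intermediate (not isolated)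
13 | (2-bromo-6-hydroxy-4-methoxyphenyl)(3,5-dimethoxyphenyl)methanone | COc1cc(O)c(C(=O)c2cc(OC)cc(OC)c2)c(Br)c1 | intermediate
14 | 4-methoxybenzyl chloride | COc1ccc(CCl)cc1 | starting material
15 | {2-bromo-4-methoxy-6-[(4-methoxybenzyl)oxy]phenyl}(3,5-dimethoxyphenyl)methanone | COc1ccc(COc2cc(OC)cc(Br)c2C(=O)c2cc(OC)cc(OC)c2)cc1 | intermediate
16 | [{2-bromo-4-methoxy-6-[(4-methoxybenzyl)oxy]phenyl}(3,5-dimethoxyphenyl)methylidene]hydrazine (E/Z mixture) | COc1ccc(COc2cc(OC)cc(Br)c2C(=NN)c2cc(OC)cc(OC)c2)cc1 | intermediate
17 | 1-bromo-2-[diazo(3,5-dimethoxyphenyl)methyl]-5-methoxy-3-[(4-methoxybenzyl)oxy]benzene | COc1ccc(COc2cc(OC)cc(Br)c2C(=[N+]=[N-])c2cc(OC)cc(OC)c2)cc1 | intermediate (not isolated)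
18 | (2S,3R)-4-bromo-3-(3,5-dimethoxyphenyl)-6-methoxy-2-(4-methoxyphenyl)-2,3-dihydro-1-benzofuran (cis) | Brc1cc(OC)cc2c1[C@@H](c1cc(OC)cc(OC)c1)[C@@H](c1ccc(OC)cc1)O2 | intermediate
19 | (2R,3R)-4-bromo-3-(3,5-dimethoxyphenyl)-6-methoxy-2-(4-methoxyphenyl)-2,3-dihydro-1-benzofuran (trans) | Brc1cc(OC)cc2c1[C@@H](c1cc(OC)cc(OC)c1)[C@H](c1ccc(OC)cc1)O2 | intermediate
20 | (2R,3R)-3-[(2R,3R)-3-(3,5-dimethoxyphenyl)-6-methoxy-2-(4-methoxyphenyl)-2,3-dihydro-1-benzofuran-4-yl]-2-(4-methoxyphenyl)-2,3-dihydro-1-benzofuran-5-carbonitrile | N#Cc1ccc2c(c1)[C@@H](c1cc(OC)cc3c1[C@@H](c1cc(OC)cc(OC)c1)[C@H](c1ccc(OC)cc1)O3)[C@H](c1ccc(OC)cc1)O2 | intermediate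
21 | 1-{(2R,3R)-3-[(2R,3R)-3-(3,5-dimethoxyphenyl)-6-methoxy-2-(4-methoxyphenyl)-2,3-dihydro-1-benzofuran-4-yl]-2-(4-methoxyphenyl)-2,3-dihydro-1-benzofuran-5-yl}methanimine (present in the flask as its N-diisobutylaluminium derivative) | N=Cc1ccc2c(c1)[C@@H](c1cc(OC)cc3c1[C@@H](c1cc(OC)cc(OC)c1)[C@H](c1ccc(OC)cc1)O3)[C@H](c1ccc(OC)cc1)O2 | intermediate (not isolated)
22 | (2R,3R)-3-[(2R,3R)-3-(3,5-dimethoxyphenyl)-6-methoxy-2-(4-methoxyphenyl)-2,3-dihydro-1-benzofuran-4-yl]-2-(4-methoxyphenyl)-2,3-dihydro-1-benzofuran-5-carbaldehyde | O=Cc1ccc2c(c1)[C@@H](c1cc(OC)cc3c1[C@@H](c1cc(OC)cc(OC)c1)[C@H](c1ccc(OC)cc1)O3)[C@H](c1ccc(OC)cc1)O2 | intermediate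
23 | (2R,3R)-3-[(2R,3R)-3-(3,5-dihydroxyphenyl)-6-hydroxy-2-(4-hydroxyphenyl)-2,3-dihydro-1-benzofuran-4-yl]-2-(4-hydroxyphenyl)-2,3-dihydro-1-benzofuran-5-carbaldehyde | O=Cc1ccc2c(c1)[C@@H](c1cc(O)cc3c1[C@@H](c1cc(O)cc(O)c1)[C@H](c1ccc(O)cc1)O3)[C@H](c1ccc(O)cc1)O2 | target

## Step count and least certain steps

Total: 12 steps. Longest linear sequence: 8 steps (from 10 and 11 to 23, steps 5 to 12). The branch from 1 and 2 runs to 7 steps (steps 1 to 4 and 10 to 12).

**Step 3 (key step).** The alkoxide of 7 may fragment by retro-aldol cleavage and recombine, or dehydrate by E1cB, faster than it displaces fluoride; this would cost material and erode the configuration at C2. The cause is that the C3 enolate forms first and, being conjugated with ring A, lowers the electrophilicity of C7a, so closure must go through the minor alkoxide tautomer. The fallback forms the C2–C3 bond by carbenoid C–H insertion instead. It sets out from 1: SNAr with 4-methoxybenzyl alcohol (NaH, DMF, 0 °C) gives 3-bromo-4-[(4-methoxybenzyl)oxy]benzonitrile F1; coupling with 3 under the conditions of step 1 gives methyl 2-{5-cyano-2-[(4-methoxybenzyl)oxy]phenyl}acetate F2; diazo transfer (4-acetamidobenzenesulfonyl azide, DBU, MeCN) gives methyl 2-{5-cyano-2-[(4-methoxybenzyl)oxy]phenyl}-2-diazoacetate F3; Rh2(S-PTTL)4 or its mirror image (whichever gives 2R), toluene, −60 °C, should give by 1,5 C–H insertion the cis ester methyl (2R,3S)-5-cyano-2-(4-methoxyphenyl)-2,3-dihydro-1-benzofuran-3-carboxylate F4; NaOMe in MeOH epimerises C3, and the route is rejoined at 8.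

**Step 10.** The C4'–Br bond is flanked by C3a' and lies peri to the C3' aryl group, so oxidative addition and, above all, C–C reductive elimination at nickel may be slow. The C3 radical would then be lost to dimerisation or to hydrogen abstraction (protodecarboxylation); incomplete trans selectivity at C3 is the second concern. The fallback is a thermal decarboxylative Negishi coupling with a preformed aryl nucleophile and sets out from 9 and 19. Acid 9 with N-hydroxyphthalimide and N,N'-diisopropylcarbodiimide gives the redox-active ester 1,3-dioxoisoindolin-2-yl (2R,3R)-5-cyano-2-(4-methoxyphenyl)-2,3-dihydro-1-benzofuran-3-carboxylate F5. Bromide 19 with n-BuLi (THF, −78 °C) gives [(2R,3R)-3-(3,5-dimethoxyphenyl)-6-methoxy-2-(4-methoxyphenyl)-2,3-dihydro-1-benzofuran-4-yl]lithium F6, which ZnCl2 converts into chloro[(2R,3R)-3-(3,5-dimethoxyphenyl)-6-methoxy-2-(4-methoxyphenyl)-2,3-dihydro-1-benzofuran-4-yl]zinc F7. NiCl2·glyme and dtbbpy in THF/DMF then couple F5 with F7, and the route is rejoined at 20.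

**Step 7.** Condensation at a carbonyl shielded on both sides may be slow and incomplete; at forcing temperature, azine formation or attack of the hydrazone nitrogen on the C–Br carbon (indazole formation) may take over. The fallback replaces the equilibrium condensation by a Lewis-acid-catalysed silyl-hydrazone transfer that is driven by Si–O bond formation. It sets out from 15: 1,2-bis(tert-butyldimethylsilyl)hydrazine with Sc(OTf)3 (1 mol%), CHCl3, 60 °C, gives 1-(tert-butyldimethylsilyl)-2-[{2-bromo-4-methoxy-6-[(4-methoxybenzyl)oxy]phenyl}(3,5-dimethoxyphenyl)methylidene]hydrazine F8; Bu4NF, THF/MeOH, 0 °C, removes silicon, and the route is rejoined at 16.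

**Step 8.** The ortho bromine may twist the carbenoid out of its usual geometry, giving poor facial selectivity or a poor cis preference. The carbenoid may also be diverted to azine formation with unreacted diazo compound, or to attack on the ether oxygen with ylide rearrangement. The fallback is the [4+1] annulation discussed as Alternative 3 and sets out from 13. NaBH4 (MeOH, 0 °C) gives 3-bromo-2-[(3,5-dimethoxyphenyl)(hydroxy)methyl]-5-methoxyphenol F9; p-toluenesulfinic acid converts it into sulfone A7; Cs2CO3 (CH2Cl2, −20 °C) in the presence of sulfonium salt A8 should then give the trans ring directly. The route is rejoined at 19, and steps 6, 7 and 9 fall away.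

**Step 12.** The Lewis acid may ionise the two para-oxygenated benzylic C–O bonds, and elimination or intermolecular Friedel–Crafts capture may then compete with re-closure. The boron-activated aldehyde may condense with the electron-rich rings, and cleavage of all five ethers may be incomplete. The fallback reverses the order of the last two operations, so that the Lewis acid meets a nitrile, which cannot condense. It sets out from 20: BBr3 (CH2Cl2, −78 → 0 °C) gives (2R,3R)-3-[(2R,3R)-3-(3,5-dihydroxyphenyl)-6-hydroxy-2-(4-hydroxyphenyl)-2,3-dihydro-1-benzofuran-4-yl]-2-(4-hydroxyphenyl)-2,3-dihydro-1-benzofuran-5-carbonitrile F10; iBu2AlH (8 equiv, five of which are consumed by the phenols), THF, −40 → 0 °C, then 1 M aq. HCl, gives the aldehyde, and the route is rejoined at 23.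

## Further compounds

F1 | step 3 | 3-bromo-4-[(4-methoxybenzyl)oxy]benzonitrile | N#Cc1ccc(OCc2ccc(OC)cc2)c(Br)c1
F2 | step 3 | methyl 2-{5-cyano-2-[(4-methoxybenzyl)oxy]phenyl}acetate | COC(=O)Cc1cc(C#N)ccc1OCc1ccc(OC)cc1
F3 | step 3 | methyl 2-{5-cyano-2-[(4-methoxybenzyl)oxy]phenyl}-2-diazoacetate | COC(=O)C(=[N+]=[N-])c1cc(C#N)ccc1OCc1ccc(OC)cc1
F4 | step 3 | methyl (2R,3S)-5-cyano-2-(4-methoxyphenyl)-2,3-dihydro-1-benzofuran-3-carboxylate | N#Cc1ccc2c(c1)[C@H](C(=O)OC)[C@H](c1ccc(OC)cc1)O2
F5 | step 10 | 1,3-dioxoisoindolin-2-yl (2R,3R)-5-cyano-2-(4-methoxyphenyl)-2,3-dihydro-1-benzofuran-3-carboxylate | N#Cc1ccc2c(c1)[C@@H](C(=O)ON1C(=O)c3ccccc3C1=O)[C@H](c1ccc(OC)cc1)O2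
F6 | step 10 | [(2R,3R)-3-(3,5-dimethoxyphenyl)-6-methoxy-2-(4-methoxyphenyl)-2,3-dihydro-1-benzofuran-4-yl]lithium | [Li]c1cc(OC)cc2c1[C@@H](c1cc(OC)cc(OC)c1)[C@H](c1ccc(OC)cc1)O2
F7 | step 10 | chloro[(2R,3R)-3-(3,5-dimethoxyphenyl)-6-methoxy-2-(4-methoxyphenyl)-2,3-dihydro-1-benzofuran-4-yl]zinc | Cl[Zn]c1cc(OC)cc2c1[C@@H](c1cc(OC)cc(OC)c1)[C@H](c1ccc(OC)cc1)O2
F8 | step 7 | 1-(tert-butyldimethylsilyl)-2-[{2-bromo-4-methoxy-6-[(4-methoxybenzyl)oxy]phenyl}(3,5-dimethoxyphenyl)methylidene]hydrazine | COc1ccc(COc2cc(OC)cc(Br)c2C(=NN[Si](C)(C)C(C)(C)C)c2cc(OC)cc(OC)c2)cc1
F9 | step 8 | 3-bromo-2-[(3,5-dimethoxyphenyl)(hydroxy)methyl]-5-methoxyphenol (racemic) | COc1cc(O)c(C(O)c2cc(OC)cc(OC)c2)c(Br)c1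
F10 | step 12 | (2R,3R)-3-[(2R,3R)-3-(3,5-dihydroxyphenyl)-6-hydroxy-2-(4-hydroxyphenyl)-2,3-dihydro-1-benzofuran-4-yl]-2-(4-hydroxyphenyl)-2,3-dihydro-1-benzofuran-5-carbonitrile | N#Cc1ccc2c(c1)[C@@H](c1cc(O)cc3c1[C@@H](c1cc(O)cc(O)c1)[C@H](c1ccc(O)cc1)O3)[C@H](c1ccc(O)cc1)O2
A1 | alternative 1 | 3,5-dimethoxy-2-(trimethylsilyl)phenyl trifluoromethanesulfonate | COc1cc(OC)c([Si](C)(C)C)c(OS(=O)(=O)C(F)(F)F)c1
A2 | alternative 1 | methyl 3-(3,5-dimethoxyphenyl)-3-oxopropanoate | COC(=O)CC(=O)c1cc(OC)cc(OC)c1
A3 | alternative 1 | methyl 2-[2-(3,5-dimethoxybenzoyl)-3,5-dimethoxyphenyl]acetate | COC(=O)Cc1cc(OC)cc(OC)c1C(=O)c1cc(OC)cc(OC)c1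
A4 | alternative 2 | 3-[(2R,3R)-5-bromo-2-(4-methoxyphenyl)-2,3-dihydro-1-benzofuran-3-yl]-1-(3,5-dimethoxyphenyl)prop-2-yn-1-one | Brc1ccc2c(c1)[C@@H](C#CC(=O)c1cc(OC)cc(OC)c1)[C@H](c1ccc(OC)cc1)O2
A5 | alternative 2 | 1,3-dimethoxy-1-(trimethylsilyloxy)buta-1,3-diene (Brassard diene) | COC(=C)C=C(OC)O[Si](C)(C)C
A6 | alternative 2 | {2-[(2R,3R)-5-bromo-2-(4-methoxyphenyl)-2,3-dihydro-1-benzofuran-3-yl]-6-hydroxy-4-methoxyphenyl}(3,5-dimethoxyphenyl)methanone | Brc1ccc2c(c1)[C@@H](c1cc(OC)cc(O)c1C(=O)c1cc(OC)cc(OC)c1)[C@H](c1ccc(OC)cc1)O2
A7 | alternative 3 | 3-bromo-2-[(3,5-dimethoxyphenyl)(4-methylbenzenesulfonyl)methyl]-5-methoxyphenol (racemic) | COc1cc(O)c(C(c2cc(OC)cc(OC)c2)S(=O)(=O)c2ccc(C)cc2)c(Br)c1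
A8 | alternative 3 | (2R,5R)-1-(4-methoxybenzyl)-2,5-dimethylthiolan-1-ium trifluoromethanesulfonate | C[C@@H]1CC[C@@H](C)[S+]1Cc1ccc(OC)cc1.[O-]S(=O)(=O)C(F)(F)F
A9 | alternative 3 | (2R,3R)-4-bromo-3-(3,5-dimethoxyphenyl)-6-methoxy-2-(4-methoxyphenyl)-2,3-dihydro-1-benzofuran (identical with 19) | Brc1cc(OC)cc2c1[C@@H](c1cc(OC)cc(OC)c1)[C@H](c1ccc(OC)cc1)O2
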